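## Retrosynthetic overview
1. Septeremophilane E ⇒ remove the side-chain silyl ether and lower C7 from the diosphenol to CH2 ⇒ a 3β-acyloxy-1,9-dien-8-one that already carries the complete side chain.
2. Rings A and B are disconnected together. An intramolecular Diels–Alder reaction of an acyclic (E)-1-acyloxy vinylallenyl ketone forms C3–C4 and C5–C10 and sets C3, C4 and C5 in one event.
3. The axially chiral vinylallene ⇒ 1,5-prototropic shift of an acyclic enynone allylic ester.
4. The enynone ester ⇒ ester bond plus C8–C9 bond ⇒ side-chain acid, pent-2-en-4-yn-1-ol and ethyl (E)-4-methylhex-4-enoate. The last comes from a Johnson–Claisen reaction whose alkene geometry encodes the cis C4/C5 methyl groups.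
5. The side-chain acid ⇒ butanal, formaldehyde and triethyl 4-phosphonocrotonate (enamine-catalysed hydroxymethylation, then vinylogous olefination).

**Numbering.** Core atoms carry eremophilane numbers: C1–C10, with the ester on C3, methyl groups on C4 and C5, and the ketone at C8. Side-chain atoms are primed.

**Assumption.** One enantiomer of the guanidine of step 7 is taken to give the (aR) allene axis, and a calibration run settles which. Pent-2-en-4-yn-1-ol is used as its (E) isomer.

## Route

Step 1
Reactants: 1 3-methylbut-3-en-2-ol (racemic); 2 triethyl orthoacetate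
Product: 4 ethyl (E)-4-methylhex-4-enoate, via mixed ketene acetal 3 (not isolated)
Conditions: EtCO2H (5 mol %), 2 (5 equiv, neat), 140 °C, EtOH distilled off
Reagents that add atoms: none
Why: Johnson–Claisen rearrangement, in which the chair [3,3] transition state of ketene acetal 3 holds the carbinol methyl equatorial and gives the (E)-trisubstituted alkene (both methyl groups cis), the geometry that later fixes the cis C4/C5 dimethyl relationship.

Step 2
Reactants: 4 ethyl (E)-4-methylhex-4-enoate; 5 (E)-pent-2-en-4-yn-1-ol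
Product: 8 (2E,9E)-1-hydroxy-9-methylundeca-2,9-dien-4-yn-6-one, via Weinreb amide 6 (not isolated), via dilithiated pentenynol 7 (not isolated)
Conditions: 4, MeNH(OMe)·HCl, i-PrMgCl, THF, −20 °C; separately 5, n-BuLi (2.1 equiv), THF, −78 °C; combine, −78 → 0 °C; aq NH4Cl
Reagents that add atoms: N,O-dimethylhydroxylamine hydrochloride, CNOC.Cl (its MeN(OMe) unit stays only in 6); n-butyllithium, [Li]CCCC (its lithium stays only in 7)
Why: Weinreb ketone synthesis in one flask, in which the chelated tetrahedral adduct of amide 6 with the acetylide carbon of 7 survives until the quench, so only mono-addition occurs, the alkoxide end of 7 is a spectator, and no stereocentre is formed.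

Step 3
Reactants: 9 butanal; 10 formaldehyde (37 % aqueous)
Product: 12 (S)-2-{[(tert-butyldimethylsilyl)oxy]methyl}butanal, via (S)-2-(hydroxymethyl)butanal 11 (not isolated)
Conditions: (R)-α,α-diphenylprolinol trimethylsilyl ether (10 mol %), pH 7 phosphate buffer, PhMe, rt; organic phase separated and dried; TBSCl, imidazole, CH2Cl2, 0 °C
Reagents that add atoms: tert-butyldimethylsilyl chloride, CC(C)(C)[Si](C)(C)Cl
Why: Enamine-catalysed α-hydroxymethylation (cross-aldol with formaldehyde), in which the diarylprolinol silyl ether shields one enamine face and sets the side-chain stereocentre (S in the aldehyde, R in the final chain), and immediate silylation stops retro-aldol and hemiacetal oligomerisation.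

Step 4
Reactants: 12 (S)-2-{[(tert-butyldimethylsilyl)oxy]methyl}butanal; 13 triethyl 4-phosphonocrotonate
Product: 15 ethyl (2E,4E,6R)-6-{[(tert-butyldimethylsilyl)oxy]methyl}octa-2,4-dienoate, via lithiated phosphonate 14 (not isolated)
Conditions: 13, LiN(SiMe3)2, THF, −78 °C; then 12, −78 → 0 °C
Reagents that add atoms: LiN(SiMe3)2, [Li]N([Si](C)(C)C)[Si](C)(C)C (its lithium stays only in 14)
Why: Vinylogous Horner–Wadsworth–Emmons olefination, in which the stabilised allylic phosphonate anion gives the (E,E)-dienoate and addition at −78 °C leaves the α-stereocentre of the aldehyde unepimerised.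

Step 5
Reactants: 15 ethyl (2E,4E,6R)-6-{[(tert-butyldimethylsilyl)oxy]methyl}octa-2,4-dienoate
Product: 16 (2E,4E,6R)-6-{[(tert-butyldimethylsilyl)oxy]methyl}octa-2,4-dienoic acid
Conditions: LiOH, THF/MeOH/H2O, rt; 1 M HCl to pH 4, 0 °C
Reagents that add atoms: lithium hydroxide, [Li+].[OH-] (oxygen of the new acid OH)
Why: Ester saponification, in which hydroxide attacks only the ethyl ester while the primary TBS ether and the remote C6′ stereocentre are untouched.

Step 6
Reactants: 8 (2E,9E)-1-hydroxy-9-methylundeca-2,9-dien-4-yn-6-one; 16 (2E,4E,6R)-6-{[(tert-butyldimethylsilyl)oxy]methyl}octa-2,4-dienoic acid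
Product: 17 (2E,9E)-9-methyl-6-oxoundeca-2,9-dien-4-yn-1-yl (2E,4E,6R)-6-{[(tert-butyldimethylsilyl)oxy]methyl}octa-2,4-dienoate
Conditions: EDC·HCl, DMAP (10 mol %), CH2Cl2, 0 °C
Reagents that add atoms: none
Why: Steglich-type carbodiimide esterification of an unhindered primary allylic alcohol, mild enough to leave the enynone untouched, with no stereocentre formed or disturbed.

Step 7
Reactants: 17 (2E,9E)-9-methyl-6-oxoundeca-2,9-dien-4-yn-1-yl (2E,4E,6R)-6-{[(tert-butyldimethylsilyl)oxy]methyl}octa-2,4-dienoate
Product: 19 bicyclic dienone ester (4aR,5R,6S)-4a,5-dimethyl-2-oxo-2,3,4,4a,5,6-hexahydronaphthalen-6-yl (2E,4E,6R)-6-{[(tert-butyldimethylsilyl)oxy]methyl}octa-2,4-dienoate, via (aR)-vinylallenone 18 (not isolated)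
Conditions: the appropriate enantiomer of trans-2,6-di-tert-butyl-2,3,5,6-tetrahydro-1H-imidazo[1,2-a]imidazole (chiral bicyclic guanidine, 10 mol %), BHT (5 mol %), PhMe (0.002 M), 80 °C, 72 h
Reagents that add atoms: none
Why: Proposed new method: the guanidine removes the ε-proton (C3–H) of the enynone, and its guanidinium, hydrogen-bonded to the C8 oxygen of the extended trienolate, returns the proton to one face of C9, a 1,5-prototropic shift that creates the (aR) allene axis (closest known reaction type: chiral-guanidine-catalysed 3-alkynoate-to-allenoate isomerisation); at 2 mM the bimolecular reverse proton transfer should be slower than the unimolecular intramolecular Diels–Alder reaction of the vinylallene (a known type with axial-to-central chirality transfer), so the axis is trapped before it racemises and the unreactive (Z)-enol ester is fed back through the same equilibrium; the tether on C9 can reach C10 only from the face it occupies and only in the exo orientation, so the two cis methyl groups lie endo and end up cis to the outside (E)-acyloxy group, which closes rings A and B together and sets C3, C4 and C5 (3β,4β,5β) at once.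

Step 8
Reactants: 19 bicyclic dienone ester
Product: 21 7α-hydroxy ketone (3R,4aR,5R,6S)-3-hydroxy-4a,5-dimethyl-2-oxo-2,3,4,4a,5,6-hexahydronaphthalen-6-yl (2E,4E,6R)-6-{[(tert-butyldimethylsilyl)oxy]methyl}octa-2,4-dienoate, via sodium enolate 20 (not isolated)
Conditions: NaN(SiMe3)2 (1.05 equiv), THF, −78 °C; 2-(phenylsulfonyl)-3-phenyloxaziridine, −78 °C; AcOH
Reagents that add atoms: 2-(phenylsulfonyl)-3-phenyloxaziridine, O=S(=O)(c1ccccc1)N1OC1c1ccccc1 (oxygen atom); NaN(SiMe3)2, [Na]N([Si](C)(C)C)[Si](C)(C)C (its sodium stays only in 20)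
Why: Davis oxidation of the kinetic cross-conjugated α′-enolate, in which C7–H is the fastest proton to be removed at −78 °C and the oxaziridine approaches anti to the axial C5 methyl to give the 7α-alcohol, a stereocentre that is erased in step 9.

Step 9
Reactants: 21 7α-hydroxy ketone
Product: 23 diosphenol silyl ether (4aS,5R,6S)-3-hydroxy-4a,5-dimethyl-2-oxo-2,4a,5,6-tetrahydronaphthalen-6-yl (2E,4E,6R)-6-{[(tert-butyldimethylsilyl)oxy]methyl}octa-2,4-dienoate, via 7,8-diketone 22 (not isolated)
Conditions: Dess–Martin periodinane, CH2Cl2, 0 °C → rt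
Reagents that add atoms: none
Why: Dess–Martin oxidation of the acyloin gives diketone 22, which enolises at once toward C6 to the hydrogen-bonded cross-conjugated diosphenol, while C3, C4 and C5 are not enolisable and stay intact.

Step 10
Reactants: 23 diosphenol silyl ether
Product: 24 Septeremophilane E
Conditions: HF·pyridine, pyridine/THF, 0 °C → rt
Reagents that add atoms: none
Why: Fluoride-mediated cleavage of the primary TBS ether under buffered conditions, which spares the allylic dienoate ester and the diosphenol and touches no stereocentre.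

## Compound list
1 | 3-methylbut-3-en-2-ol (racemic) | CC(O)C(C)=C | starting material
2 | triethyl orthoacetate | CC(OCC)(OCC)OCC | starting material
3 | 1-ethoxyvinyl 3-methylbut-3-en-2-yl ether (mixed ketene acetal) | C=C(OCC)OC(C)C(C)=C | intermediate
4 | ethyl (E)-4-methylhex-4-enoate | C/C=C(\C)CCC(=O)OCC | intermediate
5 | (E)-pent-2-en-4-yn-1-ol | C#C/C=C/CO | starting material
6 | (E)-N-methoxy-N,4-dimethylhex-4-enamide | C/C=C(\C)CCC(=O)N(C)OC | intermediate
7 | dilithiated (E)-pent-2-en-4-yn-1-ol | [Li]C#C/C=C/CO[Li] | intermediate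
8 | (2E,9E)-1-hydroxy-9-methylundeca-2,9-dien-4-yn-6-one | C/C=C(\C)CCC(=O)C#C/C=C/CO | intermediate
9 | butanal | CCCC=O | starting material
10 | formaldehyde | C=O | starting material
11 | (S)-2-(hydroxymethyl)butanal | CC[C@H](C=O)CO | intermediate
12 | (S)-2-{[(tert-butyldimethylsilyl)oxy]methyl}butanal | CC[C@H](C=O)CO[Si](C)(C)C(C)(C)C | intermediate
13 | triethyl 4-phosphonocrotonate | CCOC(=O)/C=C/CP(=O)(OCC)OCC | starting material
14 | lithiated triethyl 4-phosphonocrotonate | CCOC(=O)/C=C/[CH-]P(=O)(OCC)OCC.[Li+] | intermediate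
15 | ethyl (2E,4E,6R)-6-{[(tert-butyldimethylsilyl)oxy]methyl}octa-2,4-dienoate | CC[C@H](/C=C/C=C/C(=O)OCC)CO[Si](C)(C)C(C)(C)C | intermediate
16 | (2E,4E,6R)-6-{[(tert-butyldimethylsilyl)oxy]methyl}octa-2,4-dienoic acid | CC[C@H](/C=C/C=C/C(=O)O)CO[Si](C)(C)C(C)(C)C | intermediate
17 | enynone ester, (2E,9E)-9-methyl-6-oxoundeca-2,9-dien-4-yn-1-yl ester of 16 | CC[C@H](/C=C/C=C/C(=O)OC/C=C/C#CC(=O)CC/C(C)=C/C)CO[Si](C)(C)C(C)(C)C | intermediate
18 | (aR)-vinylallenone, (1E,9E)-9-methyl-6-oxoundeca-1,3,4,9-tetraen-1-yl ester of 16 | CC[C@H](/C=C/C=C/C(=O)O/C=C/C([H])=[C@]=C([H])C(=O)CC/C(C)=C/C)CO[Si](C)(C)C(C)(C)C | intermediate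
19 | bicyclic dienone ester (3β-acyloxy, 4β,5β-dimethyl, 1,9-dien-8-one) | CC[C@H](/C=C/C=C/C(=O)O[C@H]1C=CC2=CC(=O)CC[C@]2(C)[C@H]1C)CO[Si](C)(C)C(C)(C)C | intermediate
20 | sodium C7,C8-enolate of 19 | CC[C@H](/C=C/C=C/C(=O)O[C@H]1C=CC2=CC(O[Na])=CC[C@]2(C)[C@H]1C)CO[Si](C)(C)C(C)(C)C | intermediate
21 | 7α-hydroxy ketone | CC[C@H](/C=C/C=C/C(=O)O[C@H]1C=CC2=CC(=O)[C@H](O)C[C@]2(C)[C@H]1C)CO[Si](C)(C)C(C)(C)C | intermediate
22 | 7,8-diketone | CC[C@H](/C=C/C=C/C(=O)O[C@H]1C=CC2=CC(=O)C(=O)C[C@]2(C)[C@H]1C)CO[Si](C)(C)C(C)(C)C | intermediate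
23 | diosphenol silyl ether (O-TBS Septeremophilane E) | CC[C@H](/C=C/C=C/C(=O)O[C@H]1C=CC2=CC(=O)C(O)=C[C@]2(C)[C@H]1C)CO[Si](C)(C)C(C)(C)C | intermediate
24 | Septeremophilane E | CC[C@H](/C=C/C=C/C(=O)O[C@H]1C=CC2=CC(=O)C(O)=C[C@]2(C)[C@H]1C)CO | target

## Step count
- Total step count: 10.
- Longest linear sequence: 8 (steps 3, 4, 5, 6, 7, 8, 9, 10).

## Steps most likely to fail, with fallbacks

**Step 7.** The risks are low enantioselectivity of the proton shuttle, racemisation of the axis before it is trapped, addition of the guanidine to the ynone, and a slow cycloaddition onto the unactivated trisubstituted alkene. Any leakage of the wrong axis gives a diastereomer of 19, because the side chain is enantiopure, so it can be removed by chromatography.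

The fallback builds the axis stereospecifically from a carbinol stereocentre. It sets out from 4 and 16 and comes back at 18, and therefore at 19.
- Acid 16 is added across propynal (N-methylmorpholine cat., CH2Cl2) to give the (E)-3-oxoprop-1-en-1-yl ester F1, with the (E)-enol ester geometry already fixed.
- Ester 4 is taken through amide 6 with ethynylmagnesium bromide to (E)-6-methyloct-6-en-1-yn-3-one F2.
- Me2Zn with the ProPhenol antipode that delivers the (R)-carbinol joins enal F1 and alkyne F2 to the (R)-propargylic alcohol F3.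
- Mitsunobu displacement with 2-nitrobenzenesulfonylhydrazide (PPh3, DEAD, THF, −15 °C) gives, with inversion, the (S)-sulfonylhydrazine F4.
- On warming, F4 loses the sulfinic acid to give the propargylic diazene F5.
- F5 expels N2 in a suprafacial retro-ene step (Myers allene synthesis). This places hydrogen on C9, the polarity-matched α-carbon of the ynone, and delivers (aR)-18.
- Base-free heating in dilute toluene then gives 19.

**Step 8.** The risks are competing ε-deprotonation at C3–H, attack of the enolate on the sulfonimine by-product, and over-oxidation.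

The fallback sets out from 19 and comes back at 23. It replaces enolate chemistry by enaminone cleavage and makes step 9 unnecessary.
- Heating 19 with tert-butoxybis(dimethylamino)methane condenses only the α′-methylene and gives the 7-(dimethylaminomethylidene) ketone F6.
- Dye-sensitised photooxygenation (O2, tetraphenylporphyrin, hν, CH2Cl2, −78 °C) cleaves this very electron-rich C=C through a dioxetane to diketone 22, which tautomerises to 23.

**Step 2.** The risks are an incomplete in-flask amide formation, addition of residual i-PrMgCl, and the sensitivity of the free hydroxy enynone.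

The fallback sets out from 4, 5 and 16 and comes back at 17. It forms the C8–C9 bond by carbonyl addition with the ester already in place.
- Ester 4 is reduced (i-Bu2AlH, CH2Cl2, −78 °C) to (E)-4-methylhex-4-enal F7.
- Alcohol 5 is esterified with 16 (EDC·HCl, DMAP) to the (E)-pent-2-en-4-yn-1-yl ester F8.
- Zn(OTf)2 and Et3N in toluene add the terminal alkyne of F8 to F7 to give the propargylic alcohol F9 as an inconsequential mixture of C8 epimers.
- Dess–Martin oxidation of F9 gives 17.

## Further compounds
F1 | step 7 | (E)-3-oxoprop-1-en-1-yl (2E,4E,6R)-6-{[(tert-butyldimethylsilyl)oxy]methyl}octa-2,4-dienoate | CC[C@H](/C=C/C=C/C(=O)O/C=C/C=O)CO[Si](C)(C)C(C)(C)C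
F2 | step 7 | (E)-6-methyloct-6-en-1-yn-3-one | C/C=C(\C)CCC(=O)C#C
F3 | step 7 | (1E,3R,9E)-3-hydroxy-9-methyl-6-oxoundeca-1,9-dien-4-yn-1-yl ester of 16 | CC[C@H](/C=C/C=C/C(=O)O/C=C/[C@@H](O)C#CC(=O)CC/C(C)=C/C)CO[Si](C)(C)C(C)(C)C
F4 | step 7 | (3S)-3-[1-(2-nitrophenylsulfonyl)hydrazinyl] analogue of F3 | CC[C@H](/C=C/C=C/C(=O)O/C=C/[C@H](N(N)S(=O)(=O)c1ccccc1[N+](=O)[O-])C#CC(=O)CC/C(C)=C/C)CO[Si](C)(C)C(C)(C)C
F5 | step 7 | (3S)-3-diazenyl analogue of F3 (propargylic diazene) | CC[C@H](/C=C/C=C/C(=O)O/C=C/[C@H](N=N)C#CC(=O)CC/C(C)=C/C)CO[Si](C)(C)C(C)(C)C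
F6 | step 8 | 7-[(E)-(dimethylamino)methylidene] derivative of 19 | CC[C@H](/C=C/C=C/C(=O)O[C@H]1C=CC2=CC(=O)/C(=C/N(C)C)C[C@]2(C)[C@H]1C)CO[Si](C)(C)C(C)(C)C
F7 | step 2 | (E)-4-methylhex-4-enal | C/C=C(\C)CCC=O
F8 | step 2 | (E)-pent-2-en-4-yn-1-yl (2E,4E,6R)-6-{[(tert-butyldimethylsilyl)oxy]methyl}octa-2,4-dienoate | CC[C@H](/C=C/C=C/C(=O)OC/C=C/C#C)CO[Si](C)(C)C(C)(C)C
F9 | step 2 | (2E,9E)-6-hydroxy-9-methylundeca-2,9-dien-4-yn-1-yl ester of 16 (both C8 epimers) | CC[C@H](/C=C/C=C/C(=O)OC/C=C/C#CC(O)CC/C(C)=C/C)CO[Si](C)(C)C(C)(C)C
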